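Take as your unit one percent of the starting material charged, and ask two things of it: is it lost by the time of reading, and if so, does it turn up as target?

| setting | north | east | west | Sunday's | Friday's |
|---|---|---|---|---|---|
| starting material | 0.10 M | 0.10 M | 0.10 M | 0.10 M | 0.10 M |
| reagent | 0.42 equiv | 1.7 equiv | 2 equiv | 2.00 equiv | 0.660 equiv |
| free catalyst | 7.6 mol% | 7.6 mol% | 16 mol% | 7.6 mol% | 30 mol% |
| temperature | 20 °C | 31 °C | 20 °C | 25 °C | 25 °C |
| remark | run made earlier | run made earlier | run made earlier |  |  |
| time |  |  |  | 40 min | 40 min |

| run | time / min | target / % | starting material / % |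
|---|---|---|---|
| north | 2.50 | 5 | 94 |
| north | 3.00 | 8 | 90 |
| north | 5.00 | 11 | 85 |
| north | 8.00 | 16 | 83 |
| north | 12.0 | 19 | 77 |
| north | 20.0 | 23 | 70 |
| north | 30.0 | 24 | 62 |
| east | 2.50 | 15 | 85 |
| east | 3.00 | 16 | 83 |
| east | 5.00 | 26 | 75 |
| east | 8.00 | 34 | 61 |
| east | 12.0 | 41 | 52 |
| east | 20.0 | 58 | 37 |
| east | 30.0 | 68 | 25 |
| west | 6.00 | 40 | 51 |
| west | 12.0 | 58 | 29 |
| west | 15.0 | 60 | 21 |
| west | 25.0 | 69 | 12 |
| west | 30.0 | 69 | 6 |

(standard deviation of a reading: 1.5 percentage points)

- the earlier runs were read with a standard deviation of 1.5 percentage points

* which of the two ends with the higher amount of target, in percent of the starting material charged ("neither" if they lie within 2 percentage points) (Sunday's / Friday's / neither)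
* target at the end, in percent of the starting material charged, Sunday's
* target at the end, in percent of the starting material charged, Friday's

This is my own reckoning, and it climbs a ladder of clocks, fastest first.

The first clock is the reagent's in Friday's flask. The north run opens by losing starting material at

0.0333 /min, so its reagent clock, charge over rate, is 12.6 min.

If rate follows catalyst and c(reagent), Friday's loading shortens that to

3.19 min.

That is far shorter than the 40 min of reading, so I treat reagent as the limiting reagent in Friday's flask. North has lost 38.0% against 0.42 equiv charged, so I assume one reagent per starting material lost.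

Next comes the starting-material clock. East's half-life reads 15.0 min, longer than Friday's reagent clock. Borrowed for Sunday's flask, which holds 2.00 equiv of reagent, it leaves

15.7% of the starting material.

The last rung is the fork. Target per starting material lost reads 0.632 in north, 0.734 in west and 0.907 in east. East is warmer than north at the same loading, and its share is higher. West has about twice north's catalyst at the same temperature, and its share is not lower. East and west lost more starting material than north, so, although those two also differ in catalyst and reagent, I interpolate between them on temperature as an estimate:

0.813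

This is the target share at 25 °C, target found per starting material lost. It gives

Sunday's: 68.5%; Friday's: 53.6%.

The forecast says Sunday's, with 72% (64% to 79%) for Sunday's and 37% (27% to 50%) for Friday's, which it calls “fast but reagent-limited”. On Friday's we differ: my figure is higher.

The flasks give 71.4% for Sunday's and 52.7% for Friday's.

    catalyst intermediate C → free catalyst + target (k = 3.39 /min, Ea = 90.0 kJ/mol)
    target + free catalyst ⇌ isomer of the product + free catalyst, rate k2*[free catalyst]*[target] forward; the back reaction follows from the equilibrium constant (K = 0.232, k = 5.85 /M/min, Ea = 39.0 kJ/mol, ΔH = −77.0 kJ/mol)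
    reagent + free catalyst ⇌ catalyst intermediate A (K = 3.30 /M, k = 1930 /M/min, Ea = 40.0 kJ/mol, ΔH = −83.0 kJ/mol)
    starting material + catalyst intermediate A ⇌ catalyst intermediate B (K = 34.4 /M, k = 36.7 /M/min, Ea = 46.0 kJ/mol, ΔH = −58.0 kJ/mol)
    catalyst intermediate B ⇌ by-product + catalyst intermediate C (K = 0.0500 M, k = 40.2 /min, Ea = 82.0 kJ/mol, ΔH = 0 kJ/mol)
    (constants at 25 °C)

In Friday's flask, reagent counts as run out at 36.5 min, earlier than the reading at 40 min, with 1.5% of its charge left at the reading, 35.1% of the starting material still there, and 53.6% of target after 400 min. The target share there is 0.812, and in the neighbour of Friday's charged with 2.60 equiv of reagent, where 0.021% of the starting material remains, 0.813 gives 81.3% of target against 81.1% found.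

(The numbers in the tables were computed with constants of no real substance; noise was put on by code.)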